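**Plan**
- Retrosynthesis: cut the butylidene C3=C8 (back to butanal and a butenolide CH2); then the carbocycle at C5–C6 (back to a β-vinylbutenolide on C7 and a carboxyl group on C6); then C3a–C4 and the butenolide C3a–C7a bond (back to a tetronic acid and a C7–CH2CO2R / C6–CO2H pair); that pair is the cleaved form of a sacrificial cyclopentene fused to the cyclobutane; finally C3'–aryl and C8'–propyl, back to bicyclo[3.2.0]hept-2-en-6-one.
- Forward order of rings: cyclobutanone (bought, fused to the temporary cyclopentene) → spiro-phthalide → cyclopentene cleaved → butenolide → six-membered carbocycle (last ring) → butylidene side chain.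
- Stereochemistry: C7 and the absolute configuration come from ketone 1; C8' from exo alkylation; C3' from exo aryl addition; C6 is deliberately erased (radical) and rewritten by the ring closure, which can only give the cis fusion; the Z alkene is the thermodynamic outcome of the final elimination.
- Enabling feature: the butenolide double bond C7a=C3a holds C7 and C4 cis, so a vinyl terminus C5 on C3a sits next to cyclobutane carbon C6; the lactone carbonyl C1 makes C5 the δ-acceptor position of a cross-conjugated dienyl lactone, so a carboxyl group on C6 serves as a traceless radical handle.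
- Atom labels used: butenolide C1(=O), O2, C3, C3a, C7a; carbocycle C3a, C4, C5, C6, C7, C7a; butylidene C8–C11 on C3; cyclobutane C6, C7, C3' (spiro carbon of the phthalide) and C8' (propyl-bearing).

Key step: step 10

Assumption: ketone 1 is bought as the single (1R,5S) enantiomer; if only the racemate is at hand it would first be resolved by an established enzymatic method.

**Route**

Step 1
Reactants: 1 (1R,5S)-bicyclo[3.2.0]hept-2-en-6-one; 2 1-iodopropane
Product: 3 (1S,5S,7S)-7-propylbicyclo[3.2.0]hept-2-en-6-one (propyl exo)
Conditions: LiN(iPr)2, THF, −78 °C; then 2, DMPU, −78 → −20 °C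
Reagents that add atoms: none
Why: Kinetic enolate alkylation of a cyclobutanone, in which the enolate can form only toward C8' (the other α-carbon is a bridgehead) and the electrophile enters from the convex exo face, so the propyl group is set trans to the cyclopentene ring, which is also the more stable epimer.

Step 2
Reactants: 3 (1S,5S,7S)-7-propylbicyclo[3.2.0]hept-2-en-6-one; 4 methyl 2-iodobenzoate
Product: 6 cyclopentene-fused spiro-phthalide (aryl exo and cis to propyl; lactone oxygen endo), via 2-(methoxycarbonyl)phenylmagnesium chloride 5 (not isolated)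
Conditions: 4, iPrMgCl·LiCl, THF, −40 °C; then 3, LaCl3·2LiCl, −40 °C → rt; aq. NH4Cl
Reagents that add atoms: none
Why: Iodine–magnesium exchange followed by 1,2-addition of the arylmagnesium reagent to the cyclobutanone and lactonisation of the alkoxide onto the ortho ester should occur on the convex exo face, because the line of approach to C3' passes over the transannular carbon C6, whose endo substituent (the cyclopentene) blocks the concave face more than the laterally placed exo-propyl blocks the convex one; this sets C3' with the lactone oxygen cis to the ring arms.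

Step 3
Reactants: 6 cyclopentene-fused spiro-phthalide
Product: 7 cyclobutane diacid (CO2H on C6 and CH2CO2H on C7 cis to each other and to the lactone oxygen)
Conditions: RuCl3·xH2O (cat.), NaIO4, EtOAc/MeCN/H2O, rt
Reagents that add atoms: sodium periodate, [Na+].[O-]I(=O)(=O)=O
Why: Oxidative alkene cleavage by catalytically generated RuO4 converts the only C=C bond into two carboxylic acids, while the electron-poor benzo ring and the lactone are left alone and no stereocentre is touched.

Step 4
Reactants: 7 cyclobutane diacid; 8 methyl glycolate
Product: 10 C6 acid C1 glycolate ester, via cyclic anhydride 9 (not isolated)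
Conditions: Ac2O, 80 °C, then evaporation; 8, DMAP (cat.), Et3N, CH2Cl2, 0 °C → rt; dilute HCl work-up
Reagents that add atoms: none
Why: Dehydration of the cis diacid gives the six-membered cyclic anhydride, and DMAP-catalysed alcoholysis should open it at the less hindered CH2–C(=O) carbonyl (C1) rather than at the carbonyl on the cyclobutane carbon C6 (sterically governed regioselective anhydride opening).

Step 5
Reactants: 10 C6 acid C1 glycolate ester
Product: 11 tert-butyl ester at C6 (glycolate ester at C1 unchanged)
Conditions: tert-butyl 2,2,2-trichloroacetimidate, BF3·OEt2 (cat.), CH2Cl2/cyclohexane, rt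
Reagents that add atoms: tert-butyl 2,2,2-trichloroacetimidate, CC(C)(C)OC(=N)C(Cl)(Cl)Cl
Why: Acid-catalysed tert-butylation of a carboxylic acid by the imidate masks the C6 acid, the later radical precursor, against the base and the triflating agent of the next two steps.

Step 6
Reactants: 11 tert-butyl ester
Product: 12 tetronic acid on C7 (enol OH at C3a; CH2 at C3)
Conditions: LiN(SiMe3)2 (2.5 equiv), THF, −78 °C → rt; aq. HCl
Reagents that add atoms: none
Why: Dieckmann (intramolecular Claisen) condensation of an α-acyloxy ester, in which the C7a enolate attacks the glycolate methyl ester in a 5-exo-trig closure and the acidic tetronate is the thermodynamic sink; any epimerisation at C6 is harmless because that centre is rewritten in step 10.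

Step 7
Reactants: 12 tetronic acid
Product: 13 butenolide C3a triflate
Conditions: Tf2O, iPr2NEt, CH2Cl2, −78 °C
Reagents that add atoms: trifluoromethanesulfonic anhydride, O=S(=O)(OS(=O)(=O)C(F)(F)F)C(F)(F)F
Why: O-sulfonylation of the tetronic acid enol gives the vinylogous acyl triflate, the standard electrophile for cross-coupling at C3a.

Step 8
Reactants: 13 butenolide C3a triflate; 14 tributyl(vinyl)stannane
Product: 15 β-vinylbutenolide tert-butyl ester
Conditions: Pd(PPh3)4 (cat.), LiCl, THF, 65 °C
Reagents that add atoms: none
Why: Stille coupling of a 4-triflyloxybutenolide under zerovalent palladium catalysis installs the vinyl group (C4 and C5) at C3a under neutral conditions that spare both lactones and the tert-butyl ester.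

Step 9
Reactants: 15 β-vinylbutenolide tert-butyl ester
Product: 16 β-vinylbutenolide C6 carboxylic acid
Conditions: CF3CO2H/CH2Cl2 (1:4), 0 °C → rt
Reagents that add atoms: none
Why: Acidolysis of the tert-butyl ester (E1 loss of isobutene) frees the C6 acid without affecting the lactones or the electron-poor diene.

Step 10
Reactants: 16 β-vinylbutenolide C6 carboxylic acid
Product: 18 pentacyclic butenolide lacking only the butylidene (C3 = CH2), via deconjugated lactone 17 (not isolated)
Conditions: Ir[dF(CF3)ppy]2(dtbbpy)PF6 (1 mol %), K2HPO4, degassed DMF (0.01 M), blue LEDs (450 nm), rt; then DBU (cat.), rt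
Reagents that add atoms: none
Why: The carboxylate of 16 is oxidised by the excited trivalent iridium photocatalyst, CO2 is lost, and the secondary cyclobutyl radical at C6 adds to the terminal vinyl carbon C5, the δ-position of the C1(=O)–C7a=C3a–C4=C5 dienyl lactone; the resulting allylic α-acyl radical is reduced by divalent iridium to the dienolate, which is protonated at C7a to give 17 and then moved into conjugation by DBU to give 18. The closest known reaction type is the photoredox decarboxylative Giese (radical conjugate) addition, used here in its intramolecular 1,6-vinylogous form. The carbocycle C7a–C3a–C4–C5–C6–C7 closes in a 6-endo-trig radical mode by forming the C5–C6 bond. The only new stereocentre, C6, is controlled by the tether: the radical is planar, so the C6 configuration of 16 is irrelevant, and C5 can only arrive on the cyclobutane face that carries the butenolide at C7, which enforces the cis ring fusion. The step needs attack at C5 rather than C4 and cyclisation rather than premature reduction of the radical; the first is secured by the polarisation of the cross-conjugated acceptor and by the cis-locked C7a=C3a bond that places C5 next to C6 (attack at C4 would give an unstabilised primary radical), the second by intramolecularity at high dilution. The carboxyl group that has served as the differentiating handle since step 4 leaves as CO2 in the same operation.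

Step 11
Reactants: 18 pentacyclic butenolide (C3 = CH2); 19 butanal
Product: 22 CNP0248594.3 (target), via silyloxyfuran 20 (not isolated), via silyl aldol adduct 21 (not isolated)
Conditions: TBSOTf, iPr2NEt, CH2Cl2, 0 °C; then 19, −78 → 0 °C; then DBU, rt
Reagents that add atoms: none
Why: Silyl-triflate-mediated vinylogous Mukaiyama aldol addition of the in situ 2-silyloxyfuran to butanal at C3, followed by base-induced vinylogous E1cB loss of silanolate, should give the exocyclic C3=C8 bond as the Z isomer, because the E isomer would press the propyl chain against the C4 methylene.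

**Compound list**

1 | (1R,5S)-bicyclo[3.2.0]hept-2-en-6-one | O=C1C[C@@H]2C=CC[C@H]12 | starting material
2 | 1-iodopropane | CCCI | starting material
3 | (1S,5S,7S)-7-propylbicyclo[3.2.0]hept-2-en-6-one (propyl exo) | O=C1[C@@H](CCC)[C@@H]2C=CC[C@H]12 | intermediate
4 | methyl 2-iodobenzoate | COC(=O)c1ccccc1I | starting material
5 | 2-(methoxycarbonyl)phenylmagnesium chloride | COC(=O)c1ccccc1[Mg]Cl | intermediate (not isolated)
6 | 7-exo-propylspiro[bicyclo[3.2.0]hept-2-ene-6,1'-isobenzofuran]-3'-one; lactone oxygen endo (cis to the cyclopentene), aryl ring exo (cis to propyl) | CCC[C@H]1[C@@H]2C=CC[C@@H]2[C@]13OC(=O)c4ccccc43 | intermediate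
7 | 2-(carboxymethyl)-3'-oxo-4-propylspiro[cyclobutane-1,1'-isobenzofuran]-3-carboxylic acid; CO2H (C6) and CH2CO2H (C7) cis to each other and to the lactone oxygen, propyl trans to them | CCC[C@H]1[C@H](C(=O)O)[C@H](CC(=O)O)[C@]12OC(=O)c3ccccc32 | intermediate
8 | methyl glycolate (methyl 2-hydroxyacetate) | COC(=O)CO | starting material
9 | cis-fused six-membered cyclic anhydride of diacid 7 | CCC[C@H]1[C@@H]2C(=O)OC(=O)C[C@@H]2[C@]13OC(=O)c4ccccc43 | intermediate (not isolated)
10 | diacid 7 esterified at the CH2CO2H group (C1) with methyl glycolate; free CO2H on C6 | CCC[C@H]1[C@H](C(=O)O)[C@H](CC(=O)OCC(=O)OC)[C@]12OC(=O)c3ccccc32 | intermediate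
11 | tert-butyl ester of 10 at the C6 carboxyl | CCC[C@H]1[C@H](C(=O)OC(C)(C)C)[C@H](CC(=O)OCC(=O)OC)[C@]12OC(=O)c3ccccc32 | intermediate
12 | tetronic acid (4-hydroxyfuran-2(5H)-one) attached through its 3-position (C7a) to C7; C6 tert-butyl ester | CCC[C@H]1[C@H](C(=O)OC(C)(C)C)[C@H](C2=C(O)COC2=O)[C@]13OC(=O)c4ccccc43 | intermediate
13 | 4-triflyloxybutenolide (triflate on C3a) attached at C7a to C7; C6 tert-butyl ester | CCC[C@H]1[C@H](C(=O)OC(C)(C)C)[C@H](C2=C(OS(=O)(=O)C(F)(F)F)COC2=O)[C@]13OC(=O)c4ccccc43 | intermediate
14 | tributyl(vinyl)stannane | C=C[Sn](CCCC)(CCCC)CCCC | starting material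
15 | 4-vinylbutenolide attached at C7a to C7; C6 tert-butyl ester | CCC[C@H]1[C@H](C(=O)OC(C)(C)C)[C@H](C2=C(C=C)COC2=O)[C@]13OC(=O)c4ccccc43 | intermediate
16 | 4-vinylbutenolide attached at C7a to C7; free C6 carboxylic acid | CCC[C@H]1[C@H](C(=O)O)[C@H](C2=C(C=C)COC2=O)[C@]13OC(=O)c4ccccc43 | intermediate
17 | cyclised lactone with the double bond at C3a=C4 and H on C7a (C7a epimers) | C1OC(=O)C2C1=CC[C@H]1[C@H](CCC)[C@@]3(OC(=O)c4ccccc43)[C@@H]21 | intermediate (not isolated)
18 | pentacyclic butenolide: the target skeleton with CH2 at C3 (no butylidene); cis ring fusion at C6/C7 | C1OC(=O)C2=C1CC[C@H]1[C@H](CCC)[C@@]3(OC(=O)c4ccccc43)[C@@H]21 | intermediate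
19 | butanal | CCCC=O | starting material
20 | 2-(tert-butyldimethylsilyloxy)furan derived from 18 (furan carbons C1, C3, C3a, C7a) | CC(C)(C)[Si](C)(C)Oc1occ2CC[C@H]3[C@H](CCC)[C@@]4(OC(=O)c5ccccc54)[C@H]3c12 | intermediate (not isolated)
21 | 18 bearing a 1-(tert-butyldimethylsilyloxy)butyl group on C3 (diastereomers at C3 and C8) | CCCC(O[Si](C)(C)C(C)(C)C)C1OC(=O)C2=C1CC[C@H]1[C@H](CCC)[C@@]3(OC(=O)c4ccccc43)[C@@H]21 | intermediate (not isolated)
22 | CNP0248594.3: (Z)-3-butylidene pentacyclic bis-lactone, (6S,7R,3'R,8'S) in the labels used here | CCC/C=C1\OC(=O)C2=C1CC[C@H]1[C@H](CCC)[C@@]3(OC(=O)c4ccccc43)[C@@H]21 | target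

**Summary**
Total step count: 11. Longest linear sequence: 11 steps (from ketone 1).

**Steps most likely to fail**

1. Step 10. The cyclobutyl radical at C6 may fragment by β-scission of the C7–C3' bond toward the benzylic α-oxy radical, may be reduced before it cyclises, or the dienyl lactone may be sensitised by the photocatalyst and oligomerise. Fallback (sets out from compound 10, returns at compound 18): the same ring is closed at C3a–C4 by two-electron chemistry. BH3·SMe2 reduces the free C6 acid selectively to the primary alcohol F1. TEMPO/PhI(OAc)2 oxidation gives the aldehyde F2. Wittig methylenation (Ph3P=CH2, −78 °C, to limit epimerisation at C6) gives the C6-vinyl compound F3. Dieckmann condensation with LiN(SiMe3)2 then gives the tetronic acid F4, and Tf2O/iPr2NEt the triflate F5. Hydroboration of the vinyl group with 9-BBN gives the B-alkyl borane F6, which is closed onto the triflate by an intramolecular B-alkyl Suzuki–Miyaura coupling (Pd(dppf)Cl2, AsPh3, Cs2CO3, DMF/H2O) to give 18. In this variant the cis C6/C7 relationship inherited from the cyclopentene must be kept throughout.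

2. Step 2. The exo-propyl group may erode the facial selectivity, steering the aryl nucleophile to the concave face and giving the C3' epimer. Fallback (sets out from compound 1, returns at compound 7): the order of the two stereodefining events is reversed, so that the aryl group adds while C8' is sp2 and C8' is then set by a directed hydrogenation. The cyclopentene of 1 is masked by OsO4/NMO dihydroxylation from the exo face, giving the diol F7, and acetonide formation (2,2-dimethoxypropane, TsOH) gives the acetonide F8. Aldol addition to propanal (LiN(SiMe3)2) gives the aldol F9, and one-pot mesylation–elimination (MsCl, Et3N, then DBU) gives the (E)-propylidene ketone F10. 2-Bromophenylmagnesium chloride (from 1-bromo-2-iodobenzene and iPrMgCl·LiCl) now adds from the exo face with no out-of-plane α-substituent to oppose it, giving the tertiary allylic alcohol F11. Hydroxyl-directed hydrogenation with [Ir(cod)(PCy3)(py)]PF6 delivers hydrogen to C8' on the face of the endo hydroxyl, which places propyl cis to the aryl ring in the alcohol F12. Carbonylative lactonisation (Pd(OAc)2, dppf, CO, Et3N) gives the spiro-phthalide acetonide F13. H5IO6 in aqueous THF removes the acetonide and cleaves the diol to the dialdehyde F14, and Pinnick oxidation (NaClO2) gives diacid 7.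

3. Step 6. The base may deprotonate the glycolate CH2 instead of C7a, leading to 1,2-acyl migration (Chan rearrangement) or ester scrambling rather than ring closure. Fallback (sets out from compound 7 through anhydride 9, returns at compound 12): the tetronic acid is built by intermolecular C-acylation. Anhydride 9 is opened with methanol/DMAP to the C1 methyl ester C6 acid F15, and tert-butylation as in step 5 gives the diester F16. Its ester enolate (LiN(SiMe3)2, 2.1 equiv, deprotonation at the CH2 rather than at the hindered C6 methine) is acylated with acetoxyacetyl chloride to give the γ-acetoxy-β-keto ester F17. K2CO3 in methanol removes the acetate, and the freed alkoxide lactonises onto the methyl ester to give tetronic acid 12.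

**Further compounds**

F1 | step 10 | primary alcohol: 10 with CH2OH on C6 in place of CO2H | CCC[C@H]1[C@H](CO)[C@H](CC(=O)OCC(=O)OC)[C@]12OC(=O)c3ccccc32
F2 | step 10 | aldehyde: 10 with CHO on C6 | CCC[C@H]1[C@H](C=O)[C@H](CC(=O)OCC(=O)OC)[C@]12OC(=O)c3ccccc32
F3 | step 10 | C6-vinyl glycolate ester | CCC[C@H]1[C@H](C=C)[C@H](CC(=O)OCC(=O)OC)[C@]12OC(=O)c3ccccc32
F4 | step 10 | C6-vinyl tetronic acid | CCC[C@H]1[C@H](C=C)[C@H](C2=C(O)COC2=O)[C@]13OC(=O)c4ccccc43
F5 | step 10 | C6-vinyl butenolide C3a triflate | CCC[C@H]1[C@H](C=C)[C@H](C2=C(OS(=O)(=O)C(F)(F)F)COC2=O)[C@]13OC(=O)c4ccccc43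
F6 | step 10 | B-alkyl-9-BBN adduct of F5 (boron on C4) | CCC[C@H]1[C@H](CCB2C3CCCC2CCC3)[C@H](C2=C(OS(=O)(=O)C(F)(F)F)COC2=O)[C@]13OC(=O)c4ccccc43
F7 | step 2 | exo-cis-2,3-dihydroxybicyclo[3.2.0]heptan-6-one from 1 | O=C1C[C@@H]2[C@@H](O)[C@@H](O)C[C@H]12
F8 | step 2 | acetonide of F7 | O=C1C[C@@H]2[C@H]3OC(C)(C)O[C@H]3C[C@H]12
F9 | step 2 | aldol adduct of F8 with propanal (1-hydroxypropyl on C8', diastereomers) | O=C1C(C(O)CC)[C@@H]2[C@H]3OC(C)(C)O[C@H]3C[C@H]12
F10 | step 2 | (E)-propylidene ketone | O=C1/C(=C/CC)[C@@H]2[C@H]3OC(C)(C)O[C@H]3C[C@H]12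
F11 | step 2 | tertiary allylic alcohol: 2-bromophenyl exo, OH endo | O[C@]1(c2ccccc2Br)/C(=C/CC)[C@@H]2[C@H]3OC(C)(C)O[C@H]3C[C@H]12
F12 | step 2 | hydrogenated alcohol: propyl exo, cis to aryl | O[C@]1(c2ccccc2Br)[C@@H](CCC)[C@@H]2[C@H]3OC(C)(C)O[C@H]3C[C@H]12
F13 | step 2 | spiro-phthalide acetonide (6 with the alkene replaced by the exo-diol acetonide) | CCC[C@H]1[C@@H]2[C@H]3OC(C)(C)O[C@H]3C[C@@H]2[C@]14OC(=O)c5ccccc54
F14 | step 2 | dialdehyde: CHO on C6 and CH2CHO on C7 | CCC[C@H]1[C@H](C=O)[C@H](CC=O)[C@]12OC(=O)c3ccccc32
F15 | step 6 | C1 methyl ester C6 acid | CCC[C@H]1[C@H](C(=O)O)[C@H](CC(=O)OC)[C@]12OC(=O)c3ccccc32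
F16 | step 6 | C1 methyl ester C6 tert-butyl ester | CCC[C@H]1[C@H](C(=O)OC(C)(C)C)[C@H](CC(=O)OC)[C@]12OC(=O)c3ccccc32
F17 | step 6 | γ-acetoxy-β-keto ester (acetoxyacetyl group on C7a, C7a epimers) | CCC[C@H]1[C@H](C(=O)OC(C)(C)C)[C@H](C(C(=O)OC)C(=O)COC(C)=O)[C@]12OC(=O)c3ccccc32
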